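The route rests on cutting both aryl–CH2 bonds of the 20-membered ring. The one made last, which closes the ring, joins C5 of resorcinol ring A (meta to both oxygens, beyond electrophilic substitution) to the chain terminus. The key step exploits the end-to-end symmetry of the unfunctionalised (CH2)12 tether between C5 of ring A and C4 of ring B. 1,11-Dodecadiene is hydroborated at both ends and stitched in one pot onto a bromo/chloro diaryl ether. The ring B bromide couples first. The ring A chloride then closes the macrocycle by intramolecular B-alkyl Suzuki–Miyaura coupling. The precursor is an acyclic dihalide and a plain diene.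

Key step: step 2

Remark on numbering:
- Ring A is the resorcinol-type ring: C1 carries the ether oxygen, C3 the OH and C5 the chain.
- Ring B is the trioxygenated ring: C1 carries the ether oxygen, C2 and C6 the OH groups and C4 the chain.
- The target has no stereocenter and no double-bond geometry, so no step needs stereocontrol.
- Compounds 1, 2 and 4 are assumed to be catalogue chemicals.

Step 1
Reactants: 1 4-bromo-2,6-dimethoxyphenol; 2 (3-chloro-5-methoxyphenyl)boronic acid
Product: 3 5-bromo-2-(3-chloro-5-methoxyphenoxy)-1,3-dimethoxybenzene
Conditions: Cu(OAc)2 (2 equiv), 2 (2 equiv), pyridine (5 equiv), 4 Å MS, CH2Cl2, dry air, rt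
Reagents that add atoms: none
Why: Chan–Evans–Lam coupling (transmetalation of 2 to the copper phenoxide, oxidation to trivalent copper, C–O reductive elimination) runs at room temperature, accepts phenols flanked on both ortho positions and leaves the C–Br and C–Cl bonds untouched.

Step 2
Reactants: 3 5-bromo-2-(3-chloro-5-methoxyphenoxy)-1,3-dimethoxybenzene; 4 dodeca-1,11-diene
Product: 7 tri-O-methyl macrocycle (20-membered cyclophane whose (CH2)12 chain links C5 of the 3-methoxyphenoxy ring A to C4 of the 2,6-dimethoxyphenyl ring B), via bis-borane 5 (not isolated), via seco-borane 6 (not isolated)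
Conditions: 4 (1.1 equiv), 9-BBN-H (2.2 equiv), THF, 0 °C to rt; then degassed aq K3PO4 (6 equiv), Pd(OAc)2 (10 mol %), SPhos (2-dicyclohexylphosphino-2',6'-dimethoxybiphenyl, 20 mol %), THF (about 2 mM), 65 °C, 3 added by syringe pump over 16 h
Reagents that add atoms: 9-borabicyclo[3.3.1]nonane (9-BBN-H), B1C2CCCC1CCC2 (its boron bicycle stays only in 5 and 6; 7 keeps only its hydrogen)
Why: 9-BBN-H adds anti-Markovnikov to both monosubstituted alkenes of 4 to give 5; zerovalent palladium inserts first into the weaker C–Br bond at C4 of ring B, a hydroxide-activated borane end transmetalates and reductive elimination gives seco-borane 6. Oxidative addition into the remaining C–Cl bond at C5 of ring A, intramolecular transmetalation of the second borane end and reductive elimination then form the C5(ring A)–CH2 bond and close the ring. The closest known reaction type is the macrocyclising B-alkyl Suzuki–Miyaura coupling, known both for seco aryl halide/alkylborane substrates and for the two-fold coupling of alpha,omega-bis(9-BBN)alkanes with dihaloarenes to cyclophanes. The one ring closed is the 20-membered meta,para-bridged ring (twelve CH2, three atoms of ring A, the ether oxygen, four atoms of ring B), closed end-to-end by reductive elimination from a 21-membered aryl(alkyl)palladacycle and expected to be free of angle strain. No stereocenter is formed. The step needs terminal-carbon regioselectivity in the hydroboration (secured by the bulk of 9-BBN-H), bromide-before-chloride chemoselectivity (secured by the halogen pair, both halides being within reach of the SPhos catalyst) and ring closure over chain growth (secured by slow addition of 3 to millimolar 5, so that each new bromide meets an excess of borane ends and 6 cyclises before it can accumulate).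

Step 3
Reactants: 7 tri-O-methyl macrocycle
Product: 8 target macrocycle CNP0314249.0
Conditions: BBr3 (6 equiv), CH2Cl2, −78 °C to rt; then ice-water, argon-flushed work-up
Reagents that add atoms: none
Why: BBr3 demethylation of aryl methyl ethers (Lewis acid complexation, bromide attack at the methyl carbon, hydrolysis of the aryl borates) should cleave all three O–CH3 bonds, while the diaryl ether, which offers no sp3 carbon, and the alkyl chain are inert.

Compound list
1 | 4-bromo-2,6-dimethoxyphenol | COc1cc(Br)cc(OC)c1O | starting material
2 | (3-chloro-5-methoxyphenyl)boronic acid | COc1cc(Cl)cc(c1)B(O)O | starting material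
3 | 5-bromo-2-(3-chloro-5-methoxyphenoxy)-1,3-dimethoxybenzene | COc1cc(Cl)cc(Oc2c(OC)cc(Br)cc2OC)c1 | intermediate
4 | dodeca-1,11-diene | C=CCCCCCCCCC=C | starting material
5 | 1,12-bis(9-borabicyclo[3.3.1]nonan-9-yl)dodecane (not isolated) | B1(C2CCCC1CCC2)CCCCCCCCCCCCB1C2CCCC1CCC2 | intermediate
6 | 9-{12-[4-(3-chloro-5-methoxyphenoxy)-3,5-dimethoxyphenyl]dodecyl}-9-borabicyclo[3.3.1]nonane (not isolated) | COc1cc(Cl)cc(Oc2c(OC)cc(CCCCCCCCCCCCB3C4CCCC3CCC4)cc2OC)c1 | intermediate
7 | tri-O-methyl macrocycle: (CH2)12 chain from C5 of the 3-methoxyphenoxy ring A to C4 of the 2,6-dimethoxyphenyl ring B | COc1cc2cc(c1)Oc1c(OC)cc(cc1OC)CCCCCCCCCCCC2 | intermediate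
8 | target macrocycle: (CH2)12 chain from C5 of the 3-hydroxyphenoxy ring A to C4 of the 2,6-dihydroxyphenyl ring B | Oc1cc2cc(c1)Oc1c(O)cc(cc1O)CCCCCCCCCCCC2 | target

Total step count: 3. Longest linear sequence: 3.

Steps most likely to fail

Step 2 (key step).
- Risk: the borane end of 6 may meet a second molecule of 3 before its own chloride has undergone oxidative addition. Chain growth to linear and cyclic oligomers would then overtake ring closure. Slow protodeboronation of the borane ends during the long addition would add to the loss.
- Fallback: the two aryl–alkyl bonds are made in separate operations, with a C12 unit that has only one reactive end at a time. The fallback sets out from 3. Purchased 12-bromododec-1-ene F1 is converted with Zn dust and LiCl in THF into dodec-11-en-1-ylzinc bromide F2. This undergoes a Negishi coupling at the bromide only (PdCl2(dppf), THF, 40 °C; the chloride is inert to this catalyst). The product is the isolable seco-alkene 2-(3-chloro-5-methoxyphenoxy)-5-(dodec-11-en-1-yl)-1,3-dimethoxybenzene F3.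
- Return: hydroboration of purified F3 with 9-BBN-H comes back to the route at 6, now free of any second borane end or aryl bromide. Slow addition of this solution to Pd(OAc)2/SPhos/aq K3PO4 in THF at 65 °C should give 7.

Step 1.
- Risk: oxidation of the electron-rich phenol 1 by Cu(OAc)2 and air to quinone-type material, together with protodeboronation or homocoupling of 2, may outrun the slow C–O bond formation at the doubly flanked oxygen.
- Fallback: the oxidative coupling of a boron nucleophile is replaced by a non-oxidative Ullmann-type coupling of an aryl electrophile. It sets out from 1, which is heated under argon with purchased 1-chloro-3-iodo-5-methoxybenzene F4 (CuI, picolinic acid, K3PO4, DMSO, 80 °C).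
- Return: the C–I bond reacts ahead of C–Cl and ahead of the C–Br bond of 1, which the para phenoxide deactivates. The fallback comes back to the route at 3.

Step 3.
- Risk: the two methyl ethers flanking the diaryl ether may be cleaved incompletely because of persistent borate chelates. The electron-rich triphenol may also be oxidised by air during the acidic aqueous work-up.
- Fallback: the demethylation is moved forward to the robust dihalide, and the synthesis ends with a neutral hydrogenolysis. It sets out from 3. BBr3 in CH2Cl2 gives 5-bromo-2-(3-chloro-5-hydroxyphenoxy)benzene-1,3-diol F5. Benzyl bromide, K2CO3 and DMF give its tribenzyl ether F6.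
- Return: the stitching of step 2 with 5 proceeds through the benzyl-protected seco-borane F7 to the tri-O-benzyl macrocycle F8. H2 over Pd/C in EtOAc/EtOH then comes back to the route at 8, with only a filtration as work-up.

Further compounds
F1 | step 2 | 12-bromododec-1-ene (purchased) | C=CCCCCCCCCCCBr
F2 | step 2 | dodec-11-en-1-ylzinc bromide | C=CCCCCCCCCCC[Zn]Br
F3 | step 2 | 2-(3-chloro-5-methoxyphenoxy)-5-(dodec-11-en-1-yl)-1,3-dimethoxybenzene | COc1cc(Cl)cc(Oc2c(OC)cc(CCCCCCCCCCC=C)cc2OC)c1
F4 | step 1 | 1-chloro-3-iodo-5-methoxybenzene (purchased) | COc1cc(Cl)cc(I)c1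
F5 | step 3 | 5-bromo-2-(3-chloro-5-hydroxyphenoxy)benzene-1,3-diol | Oc1cc(Cl)cc(Oc2c(O)cc(Br)cc2O)c1
F6 | step 3 | 1,3-bis(benzyloxy)-2-[3-(benzyloxy)-5-chlorophenoxy]-5-bromobenzene | Clc1cc(OCc2ccccc2)cc(Oc2c(OCc3ccccc3)cc(Br)cc2OCc2ccccc2)c1
F7 | step 3 | 9-{12-[3,5-bis(benzyloxy)-4-(3-benzyloxy-5-chlorophenoxy)phenyl]dodecyl}-9-borabicyclo[3.3.1]nonane (not isolated) | Clc1cc(OCc2ccccc2)cc(Oc2c(OCc3ccccc3)cc(CCCCCCCCCCCCB3C4CCCC3CCC4)cc2OCc2ccccc2)c1
F8 | step 3 | tri-O-benzyl macrocycle | c1ccccc1COc1cc2cc(c1)Oc1c(OCc3ccccc3)cc(cc1OCc1ccccc1)CCCCCCCCCCCC2
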